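**Synthesis plan for gnetofuran A (25): conjunctive coupling of two arenes onto a vinylboron linchpin**

## The problem

Gnetofuran A (25) is a trans-2-aryl-3-(hydroxymethyl)-2,3-dihydrobenzofuran. A guaiacyl ring (4-hydroxy-3-methoxyphenyl) sits on C2, and the fused benzene ring (ring B) carries a methoxy group at C7 and an (E)-3,5-dihydroxystyryl arm at C5. The skeleton is small, so the difficulty lies in the two adjacent stereocentres, C2 (R) and C3 (S), and in the sensitivity of the groups around them. C2 is a benzylic ether carbon para to a free phenol, so it can open to a para-quinone methide and close again; it can therefore be set last, under control of C3, and it settles in the trans arrangement. C3 has no such escape and must be set in absolute terms by a catalyst or reagent, and it must never sit next to a carbonyl group afterwards. The para-hydroxybenzyl aryl ether, the three phenols and the electron-rich (E)-stilbene do not tolerate strong acid, strong base, oxidants or light, so any oxidation has to be finished before the stilbene is in place. The enabling feature is that C2 and C3 form a two-carbon unit with exactly one aryl group on each carbon (guaiacyl on C2, ring B through C3a on C3) and that C3 also bears a one-carbon arm. This is the pattern a vinylboron compound delivers when one aryl group migrates from boron to the α-carbon and a second is delivered to the β-carbon; the boron left on C3 then stands in for the CH2OH arm. The cost of this mapping is that C2 arrives as a CH2 group and has to be oxidised later, which is feasible only because it is para to the guaiacyl oxygen.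

## Retrosynthesis

**Styryl arm.** The first cut is the C=C bond of the stilbene. Target 25 is the fourfold desilylation product of 24, and 24 is divided into aldehyde 18 and benzylic phosphonate 23. A cut at the aryl–vinyl bond instead would require a halogen on ring B that survives a bromine–lithium exchange and a palladium step. The carbonyl cut lets the formyl group of 5-bromovanillin (1) serve as the handle, masked until needed. The cut removes the oxidation-prone stilbene and the resorcinol from every earlier step. The forward olefination must be E-selective and must spare aryl silyl ethers, which is why triisopropylsilyl groups are used. Phosphonate 23 comes from 3,5-dihydroxybenzaldehyde (19) through 20, 21 and 22, and 18 is the bis-silyl ether of 17.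

**Dihydrofuran ring.** In 17 the O1–C2 bond is cut, giving the open phenol 15 through quinone methide 16. The neighbouring cuts are less attractive: O1–C7a would demand an aryl C–O coupling on a hindered ring, and C2–C3 would give up the two-carbon unit. The O1–C2 cut uses the fact that C2 is para-hydroxybenzylic and can be made electrophilic by oxidation of the guaiacyl phenol. Precursor 15 is acyclic with a single stereocentre. The forward step must oxidise the guaiacyl phenol in preference to the ring-B phenol (which is deactivated by its para formyl group), close the five-membered ring, and place the aryl group trans to the C3 arm.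

**One-carbon arm.** Phenol 15 is the unmasked form of alcohol 14. In 14 the C3–CH2OH bond is cut, leading through the homologated boronate 13 back to the secondary benzylic boronate 12. A boron atom on C3 is the natural placeholder, because insertion of a one-carbon carbenoid into a C–B bond and oxidation both proceed with retention. The forward step must insert exactly one carbon and must not disturb the MOM ethers or the dioxolane.

**Conjunctive coupling.** Boronate 12 is cut at two bonds, C3–C3a and C2–aryl. This gives three simple pieces: vinylboronic acid pinacol ester (9), aryllithium 10 and aryl triflate 8, which meet in the ate complex 11. Other routes to a 2,3-diarylpropyl stereocentre (auxiliary alkylation, asymmetric hydrogenation of a diarylacrylate) build the same centre next to a carbonyl and need more steps per bond. The forward reaction must favour the metallate shift over direct cross-coupling and must set C3 with high enantioselectivity through the chiral ligand.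

**Arene pieces.** Aryllithium 10 comes from bromide 3 by bromine–lithium exchange, and 3 from 1 through MOM ether 2. Triflate 8 comes from vanillin (4) through MOM ether 5, formate 6 and phenol 7. MOM and dioxolane are chosen because both survive organolithium reagents and both leave in one acidic operation.

## Roads not taken

**Alternative 1:** The cut removes the C3–CH2OH bond and the O1–C2 bond together and leads back to a one-carbon aldehyde and the stilbene methyl 4-(tert-butyldimethylsilyloxy)-3-methoxy-5-{(E)-2-[3-methoxy-4-(triisopropylsilyloxy)phenyl]ethenyl}benzoate A2. In the forward step a confined chiral Brønsted acid would activate the aldehyde, the alkene carbon next to ring B would attack it, and the silyl ether oxygen would trap the guaiacyl-stabilised cation with loss of silicon. The product would be methyl (2R,3S)-3-(hydroxymethyl)-7-methoxy-2-[3-methoxy-4-(triisopropylsilyloxy)phenyl]-2,3-dihydro-1-benzofuran-5-carboxylate A1.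
- Merits: ring, both stereocentres and the hydroxymethyl arm in its final oxidation state would arise in one catalytic step from a flat precursor. C2 never needs oxidation, and A1 is only an ester adjustment, an olefination and a desilylation away from the target.
- Weak points: an enantioselective intermolecular hydroxymethylation of a 1,2-diarylalkene with interception by an aryl silyl ether has no close model. Such acids are developed for simpler styrenes and tend to take up a second aldehyde to give 1,3-dioxanes. The electron-rich stilbene can dimerise under acid, and one catalyst would have to control regiochemistry, enantioselectivity and the trans relationship at once.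
- Comparison: if it worked, this road would be clearly shorter and more atom-economical. The chosen plan pays with a homologation, a late oxidation and protecting-group steps. Against that it sets a stereo-defining step whose scope covers aryl migrating groups and aryl triflates, and a C2 centre fixed by thermodynamics instead of by a second simultaneous selection.

**Alternative 2:** The cut removes C2–C3 and O1–C2 and leads to 4-bromo-2-methoxy-6-[(E)-2-nitroethenyl]phenol A4 and 1-[4-(tert-butyldimethylsilyloxy)-3-methoxybenzyl]tetrahydrothiophenium bromide A5. The ylide from A5 would add to the nitroalkene carbon next to the arene, and the phenoxide would then displace the sulfide at the ylide carbon. This formal (4+1) annulation would give (2R,3S)-5-bromo-2-[4-(tert-butyldimethylsilyloxy)-3-methoxyphenyl]-7-methoxy-3-(nitromethyl)-2,3-dihydro-1-benzofuran A3.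
- Merits: the annulation mode is known to be trans-selective. Both partners are a few steps from commercial aldehydes, and the ring forms directly with the C2 oxygen in place. The aryl bromide would allow a direct Heck reaction to the stilbene, which is a better endgame than the aldehyde and phosphonate used here.
- Weak points: asymmetric variants rely on stabilised ylides or chiral sulfides, and a semi-stabilised benzylic ylide is less secure. More seriously, the nitromethyl arm must become hydroxymethyl through a C3 aldehyde. That aldehyde is α to an arene and β to the phenoxy oxygen O1, so epimerisation at C3 and elimination to the benzofuran are both easy.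
- Comparison: this road reaches the ring faster and has the better handle on ring B. The chosen plan sets against it that C3 never sits next to a carbonyl group, and that its arm is grown by stereoretentive C–B to C–C to C–O changes.

**Alternative 3:** The cut is made at C3–C3a, which would be formed by an aryl shift from the flavanone (2R)-6-bromo-8-methoxy-2-[3-methoxy-4-(pivaloyloxy)phenyl]-2,3-dihydro-4H-chromen-4-one A7. A trivalent iodine oxidant in acidic orthoformate would attack the enol ether at C3, the ring carbon C4a would migrate from C4 to C3, and C4 would leave the ring as a methyl ester. The product would be methyl (2R,3R)-5-bromo-7-methoxy-2-[3-methoxy-4-(pivaloyloxy)phenyl]-2,3-dihydro-1-benzofuran-3-carboxylate A6.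
- Merits: the contraction is stereospecific, so C2 controls C3. The ester is one reduction from the hydroxymethyl arm, and because it is epimerisable it drifts to the favoured trans isomer. The C2–O bond is present from the start.
- Weak points: the absolute configuration rests entirely on obtaining A7 in enantioenriched form and keeping it so. Flavanones with electron-rich 2-aryl groups open reversibly to chalcones under the acidic conditions of the contraction. Migration of the 2-aryl group, which leads to an isoflavone, competes, and the bromine on the migrating ring lowers its aptitude.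
- Comparison: in diastereocontrol and oxidation level this road is as good as or better than the chosen one. The chosen plan sets against it a catalytic enantioselective step that creates a centre with no ring-opening pathway to racemisation, and a convergent assembly from three simple pieces.

Key step: step 6

Assumption: L* denotes one enantiomer of the MandyPhos ligand 1,1′-bis[bis(4-methoxy-3,5-dimethylphenyl)phosphino]-2,2′-bis[α-(dimethylamino)benzyl]ferrocene. Both enantiomers are available, and the one that leads to the (S)-boronate 12 is used.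

## Route

Step 1
Reactants: 1 5-bromovanillin (3-bromo-4-hydroxy-5-methoxybenzaldehyde)
Product: 2 3-bromo-5-methoxy-4-(methoxymethoxy)benzaldehyde
Conditions: MOMCl, i-Pr2NEt, CH2Cl2, 0 °C to rt
Reagents that add atoms: chloromethyl methyl ether (MOMCl), COCCl
Why: O-alkylation of the acidic phenol (MOM protection); the MOM group later stabilises the ortho-lithio species by chelation and leaves with acid together with the acetal.

Step 2
Reactants: 2 3-bromo-5-methoxy-4-(methoxymethoxy)benzaldehyde
Product: 3 2-[3-bromo-5-methoxy-4-(methoxymethoxy)phenyl]-1,3-dioxolane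
Conditions: (TMSOCH2)2, TMSOTf (cat.), CH2Cl2, −78 °C; pyridine quench
Reagents that add atoms: 1,2-bis(trimethylsilyloxy)ethane, C[Si](C)(C)OCCO[Si](C)(C)C
Why: Noyori acetalisation under aprotic conditions at low temperature, where the aryl MOM ether (a much less reactive formaldehyde acetal) should not ionise; the dioxolane masks the aldehyde against the organolithium reagents of steps 6 and 7.

Step 3
Reactants: 4 vanillin (4-hydroxy-3-methoxybenzaldehyde)
Product: 5 3-methoxy-4-(methoxymethoxy)benzaldehyde
Conditions: MOMCl, i-Pr2NEt, CH2Cl2, 0 °C to rt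
Reagents that add atoms: chloromethyl methyl ether (MOMCl), COCCl
Why: MOM protection of the phenol as in step 1; the ether withstands the peracid, the triflation and the organometallic steps that follow.

Step 4
Reactants: 5 3-methoxy-4-(methoxymethoxy)benzaldehyde
Product: 7 3-methoxy-4-(methoxymethoxy)phenol, via aryl formate 6 (not isolated)
Conditions: mCPBA, CH2Cl2, 0 °C to rt; NaHCO3 wash; then K2CO3 (cat.), MeOH, rt
Reagents that add atoms: 3-chloroperoxybenzoic acid (mCPBA), O=C(OO)c1cccc(Cl)c1
Why: Baeyer–Villiger (Dakin-type) oxidation; the electron-rich aryl group migrates in the Criegee intermediate to give the formate, which base-catalysed methanolysis converts to the phenol.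

Step 5
Reactants: 7 3-methoxy-4-(methoxymethoxy)phenol
Product: 8 3-methoxy-4-(methoxymethoxy)phenyl trifluoromethanesulfonate
Conditions: Tf2O, pyridine, CH2Cl2, 0 °C
Reagents that add atoms: trifluoromethanesulfonic anhydride, O=S(=O)(OS(=O)(=O)C(F)(F)F)C(F)(F)F
Why: O-sulfonylation of the phenol; the triflate is the halide-free electrophile that gives a cationic arylpalladium species in step 6.

Step 6
Reactants: 3 2-[3-bromo-5-methoxy-4-(methoxymethoxy)phenyl]-1,3-dioxolane; 9 vinylboronic acid pinacol ester (2-ethenyl-4,4,5,5-tetramethyl-1,3,2-dioxaborolane); 8 3-methoxy-4-(methoxymethoxy)phenyl trifluoromethanesulfonate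
Product: 12 2-[(1S)-1-[5-(1,3-dioxolan-2-yl)-3-methoxy-2-(methoxymethoxy)phenyl]-2-[3-methoxy-4-(methoxymethoxy)phenyl]ethyl]-4,4,5,5-tetramethyl-1,3,2-dioxaborolane, via aryllithium 10 (not isolated), via lithium vinylboronate complex 11 (not isolated)
Conditions: t-BuLi (2 equiv), Et2O, −78 °C; then 9, −78 °C to rt; solvent switch to THF; 8, Pd(OAc)2 (2 mol%), L* (2.4 mol%), KOTf, 60 °C
Reagents that add atoms: none
Why: Bromine–lithium exchange on 3 gives aryllithium 10, held by its ortho MOM oxygen, which adds to the empty orbital on boron of 9 to form the four-coordinate complex 11. Zerovalent palladium, formed from Pd(OAc)2 and L*, inserts into the C–O bond of triflate 8; because triflate does not bind, the divalent arylpalladium is cationic and takes up the electron-rich vinyl group of 11. This binding triggers a 1,2-metallate shift in which ring B moves from boron to the α-carbon anti to palladium (C3–C3a bond), and reductive elimination then joins the guaiacyl ring to the β-carbon (C2–aryl bond). The closest known reaction type is the enantioselective palladium-catalysed conjunctive cross-coupling of vinylboron ate complexes with aryl triflates, which is established for aryl migrating groups and is here only applied to new partners. No ring closes. The one new stereocentre, C3, is set by the chiral bisphosphine, which decides the alkene face bound by palladium and hence the face to which ring B migrates; the ligand enantiomer is chosen for S. The step must favour the metallate shift over direct transmetalation of the vinyl or aryl group and over β-hydride elimination; the wide bite angle of L*, the cationic palladium centre, the non-migrating pinacol ligand and the removal of bromide as KBr by KOTf should secure this. The MOM ethers, the dioxolane and the methoxy groups are spectators, and the secondary benzylic pinacol boronate should be stable to isolation.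

Step 7
Reactants: 12 2-[(1S)-1-[5-(1,3-dioxolan-2-yl)-3-methoxy-2-(methoxymethoxy)phenyl]-2-[3-methoxy-4-(methoxymethoxy)phenyl]ethyl]-4,4,5,5-tetramethyl-1,3,2-dioxaborolane
Product: 14 (2S)-2-[5-(1,3-dioxolan-2-yl)-3-methoxy-2-(methoxymethoxy)phenyl]-3-[3-methoxy-4-(methoxymethoxy)phenyl]propan-1-ol, via homologated boronate 13 (not isolated)
Conditions: BrCH2Cl, n-BuLi, THF, −78 °C to rt; then NaOH (aq), H2O2, 0 °C to rt
Reagents that add atoms: bromochloromethane, ClCBr; hydrogen peroxide, OO
Why: Matteson homologation; chloromethyllithium made in the flask adds to boron and the secondary benzylic carbon migrates with retention, displacing chloride; oxidation of the new primary C–B bond then gives the alcohol, and the C3 centre is a spectator throughout.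

Step 8
Reactants: 14 (2S)-2-[5-(1,3-dioxolan-2-yl)-3-methoxy-2-(methoxymethoxy)phenyl]-3-[3-methoxy-4-(methoxymethoxy)phenyl]propan-1-ol
Product: 15 4-hydroxy-3-[(2S)-1-hydroxy-3-(4-hydroxy-3-methoxyphenyl)propan-2-yl]-5-methoxybenzaldehyde
Conditions: 3 M HCl (aq), THF, 45 °C
Reagents that add atoms: water, O
Why: Acid-catalysed hydrolysis of the two aryl MOM acetals and the dioxolane in one operation; C3 is next to neither a carbonyl nor a leaving group and should be safe, and the released formaldehyde stays in the aqueous phase as its hydrate.

Step 9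
Reactants: 15 4-hydroxy-3-[(2S)-1-hydroxy-3-(4-hydroxy-3-methoxyphenyl)propan-2-yl]-5-methoxybenzaldehyde
Product: 17 (2R,3S)-2-(4-hydroxy-3-methoxyphenyl)-3-(hydroxymethyl)-7-methoxy-2,3-dihydro-1-benzofuran-5-carbaldehyde, via quinone methide 16 (not isolated)
Conditions: Ag2O, CH2Cl2/acetone, rt, dark
Reagents that add atoms: none
Why: Oxidative cyclisation through a para-quinone methide, a known route from 2-hydroxy-diarylalkanes to 2-aryl oxygen heterocycles; Ag2O removes two electrons and two protons from the 4-alkylguaiacol unit (the ring-B phenol, para to the formyl group, is harder to oxidise), and the ring-B phenol adds to the exocyclic carbon in a 5-exo-trig closure. The aryl group should settle trans to the C3 hydroxymethyl group, as in biomimetic phenylcoumaran formation, so C2 becomes R under control of C3.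

Step 10
Reactants: 17 (2R,3S)-2-(4-hydroxy-3-methoxyphenyl)-3-(hydroxymethyl)-7-methoxy-2,3-dihydro-1-benzofuran-5-carbaldehyde
Product: 18 (2R,3S)-7-methoxy-2-[3-methoxy-4-(triisopropylsilyloxy)phenyl]-3-[(triisopropylsilyloxy)methyl]-2,3-dihydro-1-benzofuran-5-carbaldehyde
Conditions: TIPSCl, imidazole, DMF, rt
Reagents that add atoms: triisopropylsilyl chloride, CC(C)[Si](Cl)(C(C)C)C(C)C
Why: Silylation of the phenol and the primary alcohol; it removes the acidic hydroxy groups before the basic olefination and blocks ring opening through the para-phenoxide.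

Step 11
Reactants: 19 3,5-dihydroxybenzaldehyde
Product: 20 3,5-bis(triisopropylsilyloxy)benzaldehyde
Conditions: TIPSCl, imidazole, DMF, rt
Reagents that add atoms: triisopropylsilyl chloride, CC(C)[Si](Cl)(C(C)C)C(C)C
Why: Silylation of both phenols; triisopropylsilyl aryl ethers are chosen because they resist the base of step 15 better than smaller silyl ethers.

Step 12
Reactants: 20 3,5-bis(triisopropylsilyloxy)benzaldehyde
Product: 21 [3,5-bis(triisopropylsilyloxy)phenyl]methanol
Conditions: NaBH4, MeOH/THF, 0 °C
Reagents that add atoms: none
Why: Hydride reduction of the aldehyde to the benzylic alcohol; aryl silyl ethers are untouched at this temperature.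

Step 13
Reactants: 21 [3,5-bis(triisopropylsilyloxy)phenyl]methanol
Product: 22 1-(bromomethyl)-3,5-bis(triisopropylsilyloxy)benzene
Conditions: CBr4, PPh3, CH2Cl2, 0 °C
Reagents that add atoms: carbon tetrabromide, BrC(Br)(Br)Br
Why: Appel bromination of the primary benzylic alcohol under neutral conditions that spare the silyl ethers.

Step 14
Reactants: 22 1-(bromomethyl)-3,5-bis(triisopropylsilyloxy)benzene
Product: 23 diethyl {[3,5-bis(triisopropylsilyloxy)phenyl]methyl}phosphonate
Conditions: P(OEt)3, neat, 130 °C
Reagents that add atoms: triethyl phosphite, CCOP(OCC)OCC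
Why: Michaelis–Arbuzov reaction of the benzylic bromide; the volatile bromoethane leaves the melt.

Step 15
Reactants: 18 (2R,3S)-7-methoxy-2-[3-methoxy-4-(triisopropylsilyloxy)phenyl]-3-[(triisopropylsilyloxy)methyl]-2,3-dihydro-1-benzofuran-5-carbaldehyde; 23 diethyl {[3,5-bis(triisopropylsilyloxy)phenyl]methyl}phosphonate
Product: 24 (2R,3S)-5-{(E)-2-[3,5-bis(triisopropylsilyloxy)phenyl]ethenyl}-7-methoxy-2-[3-methoxy-4-(triisopropylsilyloxy)phenyl]-3-[(triisopropylsilyloxy)methyl]-2,3-dihydro-1-benzofuran
Conditions: NaH, 15-crown-5 (cat.), THF, 0 °C to rt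
Reagents that add atoms: none
Why: Horner–Wadsworth–Emmons olefination; the benzylic phosphonate anion adds to the aryl aldehyde and the adduct collapses to the (E)-stilbene under thermodynamic control, while C2 and C3 carry no hydrogen acidic enough to be removed.

Step 16
Reactants: 24 (2R,3S)-5-{(E)-2-[3,5-bis(triisopropylsilyloxy)phenyl]ethenyl}-7-methoxy-2-[3-methoxy-4-(triisopropylsilyloxy)phenyl]-3-[(triisopropylsilyloxy)methyl]-2,3-dihydro-1-benzofuran
Product: 25 gnetofuran A, 5-{(E)-2-[(2R,3S)-2-(4-hydroxy-3-methoxyphenyl)-3-(hydroxymethyl)-7-methoxy-2,3-dihydro-1-benzofuran-5-yl]ethenyl}benzene-1,3-diol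
Conditions: TBAF, AcOH, THF, 0 °C to rt, dark
Reagents that add atoms: none
Why: Fluoride-induced cleavage of all four silyl ethers; acetic acid protonates the phenoxides as they form, so the para-hydroxybenzyl ether at C2 should not open to a quinone methide, and light is excluded to keep the stilbene E.

## Compound list

1 | 5-bromovanillin (3-bromo-4-hydroxy-5-methoxybenzaldehyde) | COc1cc(C=O)cc(Br)c1O | starting material
2 | 3-bromo-5-methoxy-4-(methoxymethoxy)benzaldehyde | COCOc1c(Br)cc(C=O)cc1OC | intermediate
3 | 2-[3-bromo-5-methoxy-4-(methoxymethoxy)phenyl]-1,3-dioxolane | COCOc1c(Br)cc(C2OCCO2)cc1OC | intermediate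
4 | vanillin (4-hydroxy-3-methoxybenzaldehyde) | COc1cc(C=O)ccc1O | starting material
5 | 3-methoxy-4-(methoxymethoxy)benzaldehyde | COCOc1ccc(C=O)cc1OC | intermediate
6 | 3-methoxy-4-(methoxymethoxy)phenyl formate | COCOc1ccc(OC=O)cc1OC | intermediate
7 | 3-methoxy-4-(methoxymethoxy)phenol | COCOc1ccc(O)cc1OC | intermediate
8 | 3-methoxy-4-(methoxymethoxy)phenyl trifluoromethanesulfonate | COCOc1ccc(OS(=O)(=O)C(F)(F)F)cc1OC | intermediate
9 | vinylboronic acid pinacol ester (2-ethenyl-4,4,5,5-tetramethyl-1,3,2-dioxaborolane) | C=CB1OC(C)(C)C(C)(C)O1 | starting material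
10 | [5-(1,3-dioxolan-2-yl)-3-methoxy-2-(methoxymethoxy)phenyl]lithium | [Li]c1cc(C2OCCO2)cc(OC)c1OCOC | intermediate
11 | lithium [5-(1,3-dioxolan-2-yl)-3-methoxy-2-(methoxymethoxy)phenyl](ethenyl)(pinacolato)borate | [Li+].C=C[B-]1(c2cc(C3OCCO3)cc(OC)c2OCOC)OC(C)(C)C(C)(C)O1 | intermediate
12 | 2-[(1S)-1-[5-(1,3-dioxolan-2-yl)-3-methoxy-2-(methoxymethoxy)phenyl]-2-[3-methoxy-4-(methoxymethoxy)phenyl]ethyl]-4,4,5,5-tetramethyl-1,3,2-dioxaborolane | COc1cc(C[C@H](B2OC(C)(C)C(C)(C)O2)c2cc(C3OCCO3)cc(OC)c2OCOC)ccc1OCOC | intermediate
13 | 2-[(2S)-2-[5-(1,3-dioxolan-2-yl)-3-methoxy-2-(methoxymethoxy)phenyl]-3-[3-methoxy-4-(methoxymethoxy)phenyl]propyl]-4,4,5,5-tetramethyl-1,3,2-dioxaborolane | COc1cc(C[C@H](CB2OC(C)(C)C(C)(C)O2)c2cc(C3OCCO3)cc(OC)c2OCOC)ccc1OCOC | intermediate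
14 | (2S)-2-[5-(1,3-dioxolan-2-yl)-3-methoxy-2-(methoxymethoxy)phenyl]-3-[3-methoxy-4-(methoxymethoxy)phenyl]propan-1-ol | COc1cc(C[C@H](CO)c2cc(C3OCCO3)cc(OC)c2OCOC)ccc1OCOC | intermediate
15 | 4-hydroxy-3-[(2S)-1-hydroxy-3-(4-hydroxy-3-methoxyphenyl)propan-2-yl]-5-methoxybenzaldehyde | COc1cc(C[C@H](CO)c2cc(C=O)cc(OC)c2O)ccc1O | intermediate
16 | 4-hydroxy-3-[(2S)-1-hydroxy-3-(3-methoxy-4-oxocyclohexa-2,5-dien-1-ylidene)propan-2-yl]-5-methoxybenzaldehyde | COC1=CC(=C[C@H](CO)c2cc(C=O)cc(OC)c2O)C=CC1=O | intermediate
17 | (2R,3S)-2-(4-hydroxy-3-methoxyphenyl)-3-(hydroxymethyl)-7-methoxy-2,3-dihydro-1-benzofuran-5-carbaldehyde | COc1cc([C@@H]2Oc3c(OC)cc(C=O)cc3[C@H]2CO)ccc1O | intermediate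
18 | (2R,3S)-7-methoxy-2-[3-methoxy-4-(triisopropylsilyloxy)phenyl]-3-[(triisopropylsilyloxy)methyl]-2,3-dihydro-1-benzofuran-5-carbaldehyde | COc1cc([C@@H]2Oc3c(OC)cc(C=O)cc3[C@H]2CO[Si](C(C)C)(C(C)C)C(C)C)ccc1O[Si](C(C)C)(C(C)C)C(C)C | intermediate
19 | 3,5-dihydroxybenzaldehyde | O=Cc1cc(O)cc(O)c1 | starting material
20 | 3,5-bis(triisopropylsilyloxy)benzaldehyde | O=Cc1cc(O[Si](C(C)C)(C(C)C)C(C)C)cc(O[Si](C(C)C)(C(C)C)C(C)C)c1 | intermediate
21 | [3,5-bis(triisopropylsilyloxy)phenyl]methanol | OCc1cc(O[Si](C(C)C)(C(C)C)C(C)C)cc(O[Si](C(C)C)(C(C)C)C(C)C)c1 | intermediate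
22 | 1-(bromomethyl)-3,5-bis(triisopropylsilyloxy)benzene | BrCc1cc(O[Si](C(C)C)(C(C)C)C(C)C)cc(O[Si](C(C)C)(C(C)C)C(C)C)c1 | intermediate
23 | diethyl {[3,5-bis(triisopropylsilyloxy)phenyl]methyl}phosphonate | CCOP(=O)(Cc1cc(O[Si](C(C)C)(C(C)C)C(C)C)cc(O[Si](C(C)C)(C(C)C)C(C)C)c1)OCC | intermediate
24 | (2R,3S)-5-{(E)-2-[3,5-bis(triisopropylsilyloxy)phenyl]ethenyl}-7-methoxy-2-[3-methoxy-4-(triisopropylsilyloxy)phenyl]-3-[(triisopropylsilyloxy)methyl]-2,3-dihydro-1-benzofuran | COc1cc([C@@H]2Oc3c(OC)cc(/C=C/c4cc(O[Si](C(C)C)(C(C)C)C(C)C)cc(O[Si](C(C)C)(C(C)C)C(C)C)c4)cc3[C@H]2CO[Si](C(C)C)(C(C)C)C(C)C)ccc1O[Si](C(C)C)(C(C)C)C(C)C | intermediate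
25 | gnetofuran A, 5-{(E)-2-[(2R,3S)-2-(4-hydroxy-3-methoxyphenyl)-3-(hydroxymethyl)-7-methoxy-2,3-dihydro-1-benzofuran-5-yl]ethenyl}benzene-1,3-diol | COc1cc([C@@H]2Oc3c(OC)cc(/C=C/c4cc(O)cc(O)c4)cc3[C@H]2CO)ccc1O | target

## Step count and least certain steps

Total step count: 16. Longest linear sequence: 10 steps, from vanillin (4) through steps 3, 4, 5, 6, 7, 8, 9, 10, 15 and 16.

**Step 6 (key step).** The most likely failure is diversion of the ate complex into direct cross-coupling: the hindered, ortho-alkoxy-substituted ring B may transmetalate to palladium instead of migrating, or residual bromide may block the cationic palladium centre. A second risk is lower enantioselectivity, because the ortho MOM group changes the geometry of the migrating ring. The fallback sets out from 3 and comes back at 12; it replaces the catalytic shift by a stoichiometric, reagent-controlled 1,2-shift (lithiation–borylation).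
- Aryllithium 10, made from 3 as before, would be quenched with i-PrOB(pin) to give 2-[5-(1,3-dioxolan-2-yl)-3-methoxy-2-(methoxymethoxy)phenyl]-4,4,5,5-tetramethyl-1,3,2-dioxaborolane F1.
- Commercial 4-(2-hydroxyethyl)-2-methoxyphenol F2 would be protected at the phenol (MOMCl, K2CO3, acetone) to give 2-[3-methoxy-4-(methoxymethoxy)phenyl]ethanol F3, then carbamoylated (i-Pr2NCOCl, Et3N, CH2Cl2, reflux) to give 2-[3-methoxy-4-(methoxymethoxy)phenyl]ethyl N,N-diisopropylcarbamate F4.
- Deprotonation with s-BuLi and (+)-sparteine in Et2O at −78 °C should remove the pro-R hydrogen and give (1R)-1-lithio-2-[3-methoxy-4-(methoxymethoxy)phenyl]ethyl N,N-diisopropylcarbamate F5.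
- Boronate F1 should add with retention to give lithium [(1R)-1-(diisopropylcarbamoyloxy)-2-[3-methoxy-4-(methoxymethoxy)phenyl]ethyl][5-(1,3-dioxolan-2-yl)-3-methoxy-2-(methoxymethoxy)phenyl](pinacolato)borate F6.
- On warming (with MgBr2·OEt2 if needed) ring B should migrate with inversion and expel the carbamate, giving 12 in the S configuration.

**Step 9.** Ag2O is a one-electron oxidant, so the guaiacyl phenoxyl radical may couple with itself instead of going on to the quinone methide. The quinone methide may also tautomerise to a styrene, which would erase C3, before the deactivated ring-B phenol adds. The fallback sets out from 15 and comes back at 17; it separates oxidation from ring closure and uses a two-electron oxidant.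
- DDQ in MeOH/CH2Cl2 at 0 °C should generate the quinone methide by hydride abstraction in a medium that traps it at once. This gives 4-hydroxy-3-[(2S)-1-hydroxy-3-(4-hydroxy-3-methoxyphenyl)-3-methoxypropan-2-yl]-5-methoxybenzaldehyde F7 as both epimers at the new ether carbon.
- BF3·OEt2 in CH2Cl2 would then ionise the para-hydroxybenzyl methyl ether, and the ring-B phenol should close the ring under thermodynamic control to trans-17.

**Step 15.** The phosphonate anion or adventitious hydroxide may strip an aryl silyl group. The freed para-phenoxide can then open the dihydrofuran through a quinone methide, and addition to the electron-rich aldehyde may be slow enough for this to compete. The fallback sets out from 18 and comes back at 24; it forms the C=C bond by palladium-catalysed vinylic substitution under weakly basic conditions.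
- Wittig methylenation (Ph3PCH3Br, KHMDS, THF, 0 °C) would give (2R,3S)-5-ethenyl-7-methoxy-2-[3-methoxy-4-(triisopropylsilyloxy)phenyl]-3-[(triisopropylsilyloxy)methyl]-2,3-dihydro-1-benzofuran F8.
- Commercial 5-iodobenzene-1,3-diol F9 would be silylated (TIPSCl, imidazole, DMF) to 1-iodo-3,5-bis(triisopropylsilyloxy)benzene F10.
- Mizoroki–Heck coupling of F8 with F10 (Pd(OAc)2, P(o-tol)3, Et3N, DMF, 90 °C) should give 24 as the E isomer.

**Step 2.** The silyl triflate may activate the aryl MOM acetal as well as the aldehyde, which would lead to exchange or loss of the MOM group. The fallback sets out from 1 and comes back at 3; it carries out the acidic acetalisation before any MOM group is present.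
- Acetylation (Ac2O, pyridine) would give 2-bromo-4-formyl-6-methoxyphenyl acetate F11, in which the acyloxy group no longer deactivates the aldehyde.
- Classical acetalisation (ethylene glycol, p-TsOH cat., toluene, Dean–Stark) would give 2-bromo-4-(1,3-dioxolan-2-yl)-6-methoxyphenyl acetate F12.
- Methanolysis (K2CO3, MeOH) would give 2-bromo-4-(1,3-dioxolan-2-yl)-6-methoxyphenol F13, and MOMCl with i-Pr2NEt would then give 3.

## Further compounds

F1 | step 6 | 2-[5-(1,3-dioxolan-2-yl)-3-methoxy-2-(methoxymethoxy)phenyl]-4,4,5,5-tetramethyl-1,3,2-dioxaborolane | COCOc1c(B2OC(C)(C)C(C)(C)O2)cc(C2OCCO2)cc1OC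
F2 | step 6 | 4-(2-hydroxyethyl)-2-methoxyphenol | COc1cc(CCO)ccc1O
F3 | step 6 | 2-[3-methoxy-4-(methoxymethoxy)phenyl]ethanol | COCOc1ccc(CCO)cc1OC
F4 | step 6 | 2-[3-methoxy-4-(methoxymethoxy)phenyl]ethyl N,N-diisopropylcarbamate | COCOc1ccc(CCOC(=O)N(C(C)C)C(C)C)cc1OC
F5 | step 6 | (1R)-1-lithio-2-[3-methoxy-4-(methoxymethoxy)phenyl]ethyl N,N-diisopropylcarbamate | COCOc1ccc(C[C@@H]([Li])OC(=O)N(C(C)C)C(C)C)cc1OC
F6 | step 6 | lithium [(1R)-1-(diisopropylcarbamoyloxy)-2-[3-methoxy-4-(methoxymethoxy)phenyl]ethyl][5-(1,3-dioxolan-2-yl)-3-methoxy-2-(methoxymethoxy)phenyl](pinacolato)borate | [Li+].COCOc1ccc(C[C@@H]([B-]2(c3cc(C4OCCO4)cc(OC)c3OCOC)OC(C)(C)C(C)(C)O2)OC(=O)N(C(C)C)C(C)C)cc1OC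
F7 | step 9 | 4-hydroxy-3-[(2S)-1-hydroxy-3-(4-hydroxy-3-methoxyphenyl)-3-methoxypropan-2-yl]-5-methoxybenzaldehyde (both epimers at C3 of the chain) | COc1cc(C(OC)[C@H](CO)c2cc(C=O)cc(OC)c2O)ccc1O
F8 | step 15 | (2R,3S)-5-ethenyl-7-methoxy-2-[3-methoxy-4-(triisopropylsilyloxy)phenyl]-3-[(triisopropylsilyloxy)methyl]-2,3-dihydro-1-benzofuran | COc1cc([C@@H]2Oc3c(OC)cc(C=C)cc3[C@H]2CO[Si](C(C)C)(C(C)C)C(C)C)ccc1O[Si](C(C)C)(C(C)C)C(C)C
F9 | step 15 | 5-iodobenzene-1,3-diol | Oc1cc(O)cc(I)c1
F10 | step 15 | 1-iodo-3,5-bis(triisopropylsilyloxy)benzene | CC(C)[Si](Oc1cc(I)cc(O[Si](C(C)C)(C(C)C)C(C)C)c1)(C(C)C)C(C)C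
F11 | step 2 | 2-bromo-4-formyl-6-methoxyphenyl acetate | CC(=O)Oc1c(Br)cc(C=O)cc1OC
F12 | step 2 | 2-bromo-4-(1,3-dioxolan-2-yl)-6-methoxyphenyl acetate | CC(=O)Oc1c(Br)cc(C2OCCO2)cc1OC
F13 | step 2 | 2-bromo-4-(1,3-dioxolan-2-yl)-6-methoxyphenol | Oc1c(Br)cc(C2OCCO2)cc1OC
A1 | alternative 1 | methyl (2R,3S)-3-(hydroxymethyl)-7-methoxy-2-[3-methoxy-4-(triisopropylsilyloxy)phenyl]-2,3-dihydro-1-benzofuran-5-carboxylate | COc1cc([C@@H]2Oc3c(OC)cc(C(=O)OC)cc3[C@H]2CO)ccc1O[Si](C(C)C)(C(C)C)C(C)C
A2 | alternative 1 | methyl 4-(tert-butyldimethylsilyloxy)-3-methoxy-5-{(E)-2-[3-methoxy-4-(triisopropylsilyloxy)phenyl]ethenyl}benzoate | COC(=O)c1cc(OC)c(O[Si](C)(C)C(C)(C)C)c(/C=C/c2ccc(O[Si](C(C)C)(C(C)C)C(C)C)c(OC)c2)c1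
A3 | alternative 2 | (2R,3S)-5-bromo-2-[4-(tert-butyldimethylsilyloxy)-3-methoxyphenyl]-7-methoxy-3-(nitromethyl)-2,3-dihydro-1-benzofuran | COc1cc([C@@H]2Oc3c(OC)cc(Br)cc3[C@H]2C[N+](=O)[O-])ccc1O[Si](C)(C)C(C)(C)C
A4 | alternative 2 | 4-bromo-2-methoxy-6-[(E)-2-nitroethenyl]phenol | COc1cc(Br)cc(/C=C/[N+](=O)[O-])c1O
A5 | alternative 2 | 1-[4-(tert-butyldimethylsilyloxy)-3-methoxybenzyl]tetrahydrothiophenium bromide | COc1cc(C[S+]2CCCC2)ccc1O[Si](C)(C)C(C)(C)C.[Br-]
A6 | alternative 3 | methyl (2R,3R)-5-bromo-7-methoxy-2-[3-methoxy-4-(pivaloyloxy)phenyl]-2,3-dihydro-1-benzofuran-3-carboxylate | COc1cc([C@@H]2Oc3c(OC)cc(Br)cc3[C@H]2C(=O)OC)ccc1OC(=O)C(C)(C)C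
A7 | alternative 3 | (2R)-6-bromo-8-methoxy-2-[3-methoxy-4-(pivaloyloxy)phenyl]-2,3-dihydro-4H-chromen-4-one | COc1cc(Br)cc2c1O[C@@H](c1ccc(OC(=O)C(C)(C)C)c(OC)c1)CC2=O
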